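(The data are calculated with constants of no real substance, noise included.)

I read this flask at 12 s and at 8.0 min, and I counted the time up to each reading in substrate lifetimes.

all flasks: substrate 0.80 M
- north-east: first nucleophile 0.50 equiv; second nucleophile 1.2 equiv; the very flask that is asked about, followed so far
- north-west: first nucleophile 0.75 equiv; second nucleophile 1.2 equiv; run made earlier
- flask: first nucleophile 0.500 equiv; second nucleophile 1.20 equiv; time 8.0 min

north-east run (percent of the substrate charged)

| time / s | other capture product / % | target / % |
|---|---|---|
| 10.0 | 1.1 | 1.2 |
| 12.0 | 1.6 | 0.7 |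
| 25.0 | 2.8 | 1.7 |
| 50.0 | 3.1 | 2.5 |
| 80.0 | 6.5 | 1.0 |

north-west run (percent of the substrate charged)

| time / min | other capture product / % | target / % |
|---|---|---|
| 0.667 | 2.7 | 4.0 |
| 1.33 | 5.6 | 2.9 |
| 2.00 | 8.2 | 2.4 |
| 2.50 | 9.9 | 2.5 |
| 3.00 | 10.9 | 2.6 |

(scatter of a reading: 0.5 percentage points)

* ratio of other capture product to target at 12 s
* ratio of other capture product to target at 8.0 min

The other capture product stood at 6.5% and 5.6% after 80.0 s in the two runs, level within the scatter, so I pooled them as 6.05%. Its slope in the north-west run eased from 0.0455 min⁻¹ of the charge to 0.0290 min⁻¹ by 3.00 min. I read this as first-order decay of substrate with rate constant k = 0.299 min⁻¹. That made N = kt = 2.39 at the late reading, N being the count of substrate lifetimes elapsed.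

By then the other capture product should have collected 90.9% of its total, Q = 18.4%, while target, which showed no build-up, should follow the remaining substrate. The north-east target readings from 25.0 s on averaged 1.73% around 0.861 min. Carried back to the start, they give a scale ρ, Q over that starting level, of 8.22. The ratio is then ρ times the excess of e^N over one: 81.8 late and, with k times 12 s in place of N, 0.507 early. One number was not enough, since N gives the growth and ρ the scale.

The forecast said 1.2 and 10: “This assumes the plateau persists”. The flask gave 0.681 and 89.6.

    second nucleophile + intermediate → other capture product (k = 0.240 M⁻¹ s⁻¹)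
    intermediate → solvolysis product (k = 1.10 s⁻¹)
    intermediate → side product (k = 0.00760 s⁻¹)
    first nucleophile + intermediate ⇌ target (K = 1.60 M⁻¹, k = 1.40 M⁻¹ s⁻¹)
    first nucleophile + target ⇌ idle adduct, settled at all times (K = 22.0 M⁻¹)
    substrate → intermediate (k = 0.00610 s⁻¹)

The 5.4% of substrate left in the flask makes N 2.92. The largest single effect on the late ratio was the way back from target to first nucleophile and intermediate: the run without it gave 0.655 against 89.6. With that way open, target, the kinetic product, stood at 0.172%, idle adduct counted in, at 8.00 min. A neighbour flask with 3.00 equiv of second nucleophile kept the same 5.4% of substrate, hence the same N, and its ratio reached 226, with 31.2% of other capture product.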